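**Strategy**

Yanuthone L is cut at the C4–C5 bond of its cyclohexenone (ring numbering: C1 CHOAc, C2 CMe, C3 =CH, C4 C=O, C5 chain-bearing epoxide carbon, C6 epoxide CH). Because the C4 carbonyl sits next to the fully substituted, oxygenated C5, this pair is an acyloin, so a chiral triazolylidene can convert the aldehyde of an acyclic Z-enal into a nucleophile that attacks a tethered farnesyl-type ketone, closing the carbocycle and creating the C5 carbinol in one operation. The precursor is a D-threitol-derived trans-dioxolane carrying the Z-enal on C1 and the β,γ-unsaturated chain ketone on C6; the ketal later yields the C1 acetate and, by inversion, the C6 epoxide terminus.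

Key step: step 16

**Remarks and assumptions**

- The ring numbering C1–C6 of the overview is used throughout. "TBDPSO-farnesyl" stands for (2E,6E,10E)-12-{[tert-butyl(diphenyl)silyl]oxy}-3,7,11-trimethyldodeca-2,6,10-trien-1-yl.
- Design choice: the terminal chain oxygen is carried as a tert-butyldiphenylsilyl ether, because a tert-butyldimethylsilyl ether on a primary allylic position would not reliably survive the aqueous acid that later opens the ketal.
- Assumption: the (5aR,10bS) antipode of the aminoindanol triazolium salt is taken as the catalyst whose facial preference matches the substrate. If the pairing proves mismatched, the (5aS,10bR) salt takes its place in the same step.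
- The starting diol 1 is the commercial acetonide of D-threitol, i.e. the reduced acetonide of D-tartrate.

**Route**

Step 1
Reactants: 1 (4R,5R)-2,3-O-isopropylidene-D-threitol
Product: 2 mono-tert-butyldimethylsilyl ether of 1
Conditions: NaH (1.0 equiv), THF, 0 °C; then TBSCl (1.0 equiv), 0 °C to rt
Reagents that add atoms: tert-butyldimethylsilyl chloride, CC(C)(C)[Si](C)(C)Cl
Why: O-silylation of the monosodium alkoxide (Williamson-type) of a C2-symmetric diol, whose two hydroxyls are equivalent, should give a single monoether and leaves both stereocentres untouched.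

Step 2
Reactants: 2 monosilyl ether
Product: 3 (4S,5R)-5-(silyloxymethyl)-2,2-dimethyl-1,3-dioxolane-4-carbaldehyde
Conditions: Dess–Martin periodinane, pyridine, CH2Cl2, 0 °C to rt
Reagents that add atoms: none
Why: Dess–Martin oxidation under buffered conditions should stop at the α-alkoxy aldehyde, and since the trans-dioxolane is the more stable ring isomer the α-centre has no drive to epimerise.

Step 3
Reactants: 3 aldehyde
Product: 4 (4R,5R)-ethynyl dioxolane silyl ether
Conditions: dimethyl (1-diazo-2-oxopropyl)phosphonate, K2CO3, MeOH, 0 °C to rt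
Reagents that add atoms: dimethyl (1-diazo-2-oxopropyl)phosphonate, COP(=O)(OC)C(=[N+]=[N-])C(C)=O
Why: Seyferth–Gilbert homologation in the Ohira–Bestmann variant converts aldehydes into terminal alkynes under mild carbonate conditions that α-alkoxy aldehydes of this dioxolane type routinely tolerate.

Step 4
Reactants: 4 terminal alkyne
Product: 5 methyl alkynoate
Conditions: n-BuLi, THF, −78 °C; then ClCO2Me, −78 to 0 °C
Reagents that add atoms: methyl chloroformate, COC(=O)Cl
Why: Deprotonation of the terminal alkyne and C-acylation of the lithium acetylide with a chloroformate is the standard alkynoate synthesis, and silyl ether and ketal are inert to it.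

Step 5
Reactants: 5 methyl alkynoate
Product: 6 methyl (2Z)-3-(dioxolanyl)but-2-enoate
Conditions: Me2CuLi (from CuI and 2 MeLi), THF, −78 °C; MeOH then aq NH4Cl at −78 °C
Reagents that add atoms: lithium dimethylcuprate, [Li+].C[Cu-]C
Why: Conjugate addition of a Gilman cuprate to an alkynoate is a syn carbocupration, so protonation of the vinylcopper at −78 °C before it equilibrates should place the dioxolane cis to the ester (Z), and an ether-type propargylic oxygen is not expelled under these conditions.

Step 6
Reactants: 6 Z-enoate silyl ether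
Product: 7 Z-enoate primary alcohol
Conditions: Bu4NF, AcOH (1:1), THF, 0 °C to rt
Reagents that add atoms: none
Why: Fluoride-mediated desilylation buffered with acetic acid frees the primary alcohol without acid catalysis, so the internal ketal cannot migrate to the terminal diol position and the Z-enoate is not isomerised.

Step 7
Reactants: 7 Z-enoate alcohol
Product: 8 methyl (2Z)-3-[(4R,5S)-5-formyl-2,2-dimethyl-1,3-dioxolan-4-yl]but-2-enoate
Conditions: Dess–Martin periodinane, pyridine, CH2Cl2, 0 °C; used at once
Reagents that add atoms: none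
Why: Dess–Martin oxidation as in step 2 should give the second α-alkoxy aldehyde without touching the enoate or its geometry.

Step 8
Reactants: 9 (2E,6E)-farnesol
Product: 10 (2E,6E)-farnesyl acetate
Conditions: Ac2O, pyridine, DMAP (cat.), CH2Cl2, rt
Reagents that add atoms: acetic anhydride, CC(=O)OC(C)=O
Why: DMAP-catalysed acetylation masks the allylic alcohol so that it survives the allylic oxidation and deactivates the proximal alkene.

Step 9
Reactants: 10 farnesyl acetate
Product: 11 (2E,6E,10E)-12-hydroxyfarnesyl acetate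
Conditions: SeO2 (cat.), t-BuOOH, salicylic acid (cat.), CH2Cl2, 0 °C to rt; stopped at partial conversion, 10 recycled
Reagents that add atoms: SeO2 (oxygen carrier), O=[Se]=O; tert-butyl hydroperoxide (stoichiometric oxygen source), CC(C)(C)OO
Why: Riley allylic oxidation (ene reaction then [2,3]-sigmatropic shift) attacks the most electron-rich terminal trisubstituted alkene at its E-methyl group, which should give the E-configured primary allylic alcohol.

Step 10
Reactants: 11 hydroxy acetate
Product: 12 TBDPS ether acetate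
Conditions: TBDPSCl, imidazole, DMF, rt
Reagents that add atoms: tert-butyl(chloro)diphenylsilane, CC(C)(C)[Si](Cl)(c1ccccc1)c1ccccc1
Why: Imidazole-promoted silylation of a primary alcohol is routine, and the tert-butyldiphenylsilyl group is chosen for its stability to the later aqueous acid.

Step 11
Reactants: 12 TBDPS ether acetate
Product: 13 TBDPSO-farnesol
Conditions: K2CO3 (cat.), MeOH, rt
Reagents that add atoms: none
Why: Carbonate-catalysed transesterification (Zemplén-type methanolysis) removes the acetate and leaves the silyl ether intact.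

Step 12
Reactants: 13 TBDPSO-farnesol
Product: 14 TBDPSO-farnesyl chloride
Conditions: N-chlorosuccinimide, Me2S, CH2Cl2, −40 to 0 °C
Reagents that add atoms: N-chlorosuccinimide, ClN1C(=O)CCC1=O
Why: Corey–Kim chlorination converts primary allylic alcohols into unrearranged allylic chlorides with retention of alkene geometry under cold, neutral conditions.

Step 13
Reactants: 14 TBDPSO-farnesyl chloride; 8 formyl Z-enoate
Product: 16 homoallylic alcohol (both carbinol epimers), via allylbarium chloride 15 (not isolated)
Conditions: BaI2, LiC12H10 (lithium biphenylide, 2 equiv), THF, rt (gives zerovalent barium); 14, −78 °C; then 8, −78 °C; aq NH4Cl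
Reagents that add atoms: none
Why: Allylic barium reagents made from zerovalent barium add to aldehydes at the α-carbon with retention of the E geometry (Barbier-type allylation), an aldehyde reacts far faster than the hindered enoate at −78 °C, and the mixed configuration of the new carbinol is immaterial because it is oxidised in step 15.

Step 14
Reactants: 16 hydroxy Z-enoate
Product: 17 Z-allylic alcohol/secondary alcohol diol
Conditions: i-Bu2AlH (excess), CH2Cl2, −78 to −20 °C; aq KNaC4H4O6 (potassium sodium tartrate)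
Reagents that add atoms: none
Why: i-Bu2AlH reduces an α,β-unsaturated ester by 1,2-addition to the allylic alcohol without changing the alkene geometry or touching ketal and silyl ether.

Step 15
Reactants: 17 diol
Product: 18 Z-enal chain ketone (cyclisation precursor)
Conditions: Dess–Martin periodinane (3 equiv), pyridine, CH2Cl2, 0 °C to rt; used directly
Reagents that add atoms: none
Why: Dess–Martin oxidation converts the primary allylic and the secondary alcohol in one operation under near-neutral conditions that should neither isomerise the Z-enal nor move the β,γ-alkene into conjugation.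

Step 16
Reactants: 18 Z-enal chain ketone
Product: 19 trans-fused acetonide of the 6-hydroxy-6-(TBDPSO-farnesyl)-3-methylcyclohexenone
Conditions: (5aR,10bS)-2-(pentafluorophenyl)-5a,10b-dihydro-4H,6H-indeno[2,1-b][1,2,4]triazolo[4,3-d][1,4]oxazin-2-ium tetrafluoroborate (20 mol %), i-Pr2NEt (20 mol %), toluene (0.02 M), 0 °C to rt, argon
Reagents that add atoms: none
Why: The carbene adds to the C4 aldehyde and proton transfer gives the Breslow dienaminol, whose C4 carbon attacks the C5 ketone while the enol proton passes to the forming alkoxide, and release of the carbene leaves the α-hydroxy enone; this is an intramolecular crossed aldehyde–ketone benzoin reaction, closest to the known triazolium-catalysed benzoin cyclisations of keto-aldehydes. The six-membered carbocycle closes in a 6-exo-trig mode, and the Z geometry of the enal together with the trans-dioxolane holds C4 within reach of C5. The C5 stereocentre is set by the ketone face that the acyl anion equivalent attacks, controlled by the aminoindanol-derived catalyst together with the adjacent C6 centre. In the closed, hydrogen-bonded transition state with the triazolium unit pseudo-equatorial the ketone oxygen lies equatorial, which is the required arrangement trans to the C6 oxygen. Chemoselectivity rests on three substrate features: only the aldehyde can form a Breslow intermediate, the homoenolate carbon C2 could only close a four-membered ring, and the C1 oxygen is a ketal ether and therefore a poor leaving group for vinylogous elimination. The electron-poor pentafluorophenyl triazolium salt and a weak amine base are chosen to favour acyl-anion over homoenolate chemistry and to spare the enolisable β,γ-unsaturated ketone.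

Step 17
Reactants: 19 acetonide ketol
Product: 20 (4R,5S,6R)-triol
Conditions: AcOH/H2O (4:1), 40 °C
Reagents that add atoms: none
Why: Acid-catalysed ketal hydrolysis should be easy for the strained trans-fused dioxolane under mild aqueous acetic acid, which leaves the tert-butyldiphenylsilyl ether, the tertiary ketol and the trisubstituted alkenes intact.

Step 18
Reactants: 20 triol
Product: 21 C1 monoacetate
Conditions: AcCl (1.05 equiv), 2,4,6-collidine, CH2Cl2, −78 to −40 °C
Reagents that add atoms: acetyl chloride, CC(=O)Cl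
Why: Kinetically controlled acylation at low temperature should select the allylic C1 hydroxyl, because the C6 hydroxyl is gauche to the substituents of the fully substituted C5 in either half-chair and the C5 hydroxyl is tertiary.

Step 19
Reactants: 21 C1 monoacetate
Product: 23 TBDPS ether of yanuthone L, via C6 mesylate 22 (not isolated)
Conditions: MsCl, Et3N, CH2Cl2, −20 °C; then DBU, 0 °C to rt
Reagents that add atoms: none
Why: Sulfonylation of the only remaining secondary hydroxyl followed by intramolecular Williamson displacement (SN2, 3-exo-tet) by the trans-disposed C5 alkoxide closes the epoxide with inversion at C6, which places the epoxide oxygen cis to the C1 acetate as in the target.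

Step 20
Reactants: 23 TBDPS ether of yanuthone L
Product: 24 yanuthone L
Conditions: HF·pyridine, pyridine, THF, 0 °C to rt
Reagents that add atoms: none
Why: Fluoride-induced Si–O cleavage with pyridine-buffered HF removes the silyl ether under weakly acidic conditions that epoxy ketones and allylic acetates normally tolerate.

**Compound list**

1 | (4R,5R)-2,2-dimethyl-1,3-dioxolane-4,5-dimethanol (2,3-O-isopropylidene-D-threitol) | OC[C@H]1OC(C)(C)O[C@@H]1CO | starting material
2 | [(4R,5R)-5-({[tert-butyl(dimethyl)silyl]oxy}methyl)-2,2-dimethyl-1,3-dioxolan-4-yl]methanol | OC[C@H]1OC(C)(C)O[C@@H]1CO[Si](C)(C)C(C)(C)C | intermediate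
3 | (4S,5R)-5-({[tert-butyl(dimethyl)silyl]oxy}methyl)-2,2-dimethyl-1,3-dioxolane-4-carbaldehyde | O=C[C@H]1OC(C)(C)O[C@@H]1CO[Si](C)(C)C(C)(C)C | intermediate
4 | tert-butyl{[(4R,5R)-5-ethynyl-2,2-dimethyl-1,3-dioxolan-4-yl]methoxy}dimethylsilane | C#C[C@H]1OC(C)(C)O[C@@H]1CO[Si](C)(C)C(C)(C)C | intermediate
5 | methyl 3-[(4R,5R)-5-({[tert-butyl(dimethyl)silyl]oxy}methyl)-2,2-dimethyl-1,3-dioxolan-4-yl]prop-2-ynoate | COC(=O)C#C[C@H]1OC(C)(C)O[C@@H]1CO[Si](C)(C)C(C)(C)C | intermediate
6 | methyl (2Z)-3-[(4R,5R)-5-({[tert-butyl(dimethyl)silyl]oxy}methyl)-2,2-dimethyl-1,3-dioxolan-4-yl]but-2-enoate | COC(=O)/C=C(/C)[C@H]1OC(C)(C)O[C@@H]1CO[Si](C)(C)C(C)(C)C | intermediate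
7 | methyl (2Z)-3-[(4R,5R)-5-(hydroxymethyl)-2,2-dimethyl-1,3-dioxolan-4-yl]but-2-enoate | COC(=O)/C=C(/C)[C@H]1OC(C)(C)O[C@@H]1CO | intermediate
8 | methyl (2Z)-3-[(4R,5S)-5-formyl-2,2-dimethyl-1,3-dioxolan-4-yl]but-2-enoate | COC(=O)/C=C(/C)[C@H]1OC(C)(C)O[C@@H]1C=O | intermediate
9 | (2E,6E)-farnesol | CC(C)=CCC/C(C)=C/CC/C(C)=C/CO | starting material
10 | (2E,6E)-farnesyl acetate | CC(C)=CCC/C(C)=C/CC/C(C)=C/COC(C)=O | intermediate
11 | (2E,6E,10E)-12-hydroxy-3,7,11-trimethyldodeca-2,6,10-trien-1-yl acetate | CC(=O)OC/C=C(\C)CC/C=C(\C)CC/C=C(\C)CO | intermediate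
12 | (2E,6E,10E)-12-{[tert-butyl(diphenyl)silyl]oxy}-3,7,11-trimethyldodeca-2,6,10-trien-1-yl acetate | CC(=O)OC/C=C(\C)CC/C=C(\C)CC/C=C(\C)CO[Si](c1ccccc1)(c1ccccc1)C(C)(C)C | intermediate
13 | (2E,6E,10E)-12-{[tert-butyl(diphenyl)silyl]oxy}-3,7,11-trimethyldodeca-2,6,10-trien-1-ol | OC/C=C(\C)CC/C=C(\C)CC/C=C(\C)CO[Si](c1ccccc1)(c1ccccc1)C(C)(C)C | intermediate
14 | tert-butyl{[(2E,6E,10E)-12-chloro-2,6,10-trimethyldodeca-2,6,10-trien-1-yl]oxy}diphenylsilane | ClC/C=C(\C)CC/C=C(\C)CC/C=C(\C)CO[Si](c1ccccc1)(c1ccccc1)C(C)(C)C | intermediate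
15 | [(2E,6E,10E)-12-{[tert-butyl(diphenyl)silyl]oxy}-3,7,11-trimethyldodeca-2,6,10-trien-1-yl]barium chloride | Cl[Ba]C/C=C(\C)CC/C=C(\C)CC/C=C(\C)CO[Si](c1ccccc1)(c1ccccc1)C(C)(C)C | intermediate (not isolated)
16 | methyl (2Z)-3-{(4R,5R)-5-[(3E,7E,11E)-13-{[tert-butyl(diphenyl)silyl]oxy}-1-hydroxy-4,8,12-trimethyltrideca-3,7,11-trien-1-yl]-2,2-dimethyl-1,3-dioxolan-4-yl}but-2-enoate (both carbinol epimers) | COC(=O)/C=C(/C)[C@H]1OC(C)(C)O[C@@H]1C(O)C/C=C(\C)CC/C=C(\C)CC/C=C(\C)CO[Si](c1ccccc1)(c1ccccc1)C(C)(C)C | intermediate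
17 | (2Z)-3-{(4R,5R)-5-[(3E,7E,11E)-13-{[tert-butyl(diphenyl)silyl]oxy}-1-hydroxy-4,8,12-trimethyltrideca-3,7,11-trien-1-yl]-2,2-dimethyl-1,3-dioxolan-4-yl}but-2-en-1-ol (both carbinol epimers) | OC/C=C(/C)[C@H]1OC(C)(C)O[C@@H]1C(O)C/C=C(\C)CC/C=C(\C)CC/C=C(\C)CO[Si](c1ccccc1)(c1ccccc1)C(C)(C)C | intermediate
18 | (2Z)-3-{(4R,5S)-5-[(3E,7E,11E)-13-{[tert-butyl(diphenyl)silyl]oxy}-4,8,12-trimethyltrideca-3,7,11-trienoyl]-2,2-dimethyl-1,3-dioxolan-4-yl}but-2-enal | O=C/C=C(/C)[C@H]1OC(C)(C)O[C@@H]1C(=O)C/C=C(\C)CC/C=C(\C)CC/C=C(\C)CO[Si](c1ccccc1)(c1ccccc1)C(C)(C)C | intermediate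
19 | (3aS,4R,7aR)-4-hydroxy-2,2,7-trimethyl-4-(TBDPSO-farnesyl)-3a,7a-dihydro-1,3-benzodioxol-5(4H)-one (trans-fused acetonide; C5 hydroxyl trans to the C6 oxygen in ring numbering) | CC1=CC(=O)[C@@](O)(C/C=C(\C)CC/C=C(\C)CC/C=C(\C)CO[Si](c3ccccc3)(c3ccccc3)C(C)(C)C)[C@H]2OC(C)(C)O[C@H]12 | intermediate
20 | (4R,5S,6R)-4,5,6-trihydroxy-3-methyl-6-(TBDPSO-farnesyl)cyclohex-2-en-1-one | CC1=CC(=O)[C@@](O)(C/C=C(\C)CC/C=C(\C)CC/C=C(\C)CO[Si](c2ccccc2)(c2ccccc2)C(C)(C)C)[C@@H](O)[C@@H]1O | intermediate
21 | (1R,5R,6S)-5,6-dihydroxy-2-methyl-4-oxo-5-(TBDPSO-farnesyl)cyclohex-2-en-1-yl acetate | CC(=O)O[C@@H]1C(C)=CC(=O)[C@@](O)(C/C=C(\C)CC/C=C(\C)CC/C=C(\C)CO[Si](c2ccccc2)(c2ccccc2)C(C)(C)C)[C@H]1O | intermediate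
22 | (1R,5R,6S)-5-hydroxy-6-[(methanesulfonyl)oxy]-2-methyl-4-oxo-5-(TBDPSO-farnesyl)cyclohex-2-en-1-yl acetate | CC(=O)O[C@@H]1C(C)=CC(=O)[C@@](O)(C/C=C(\C)CC/C=C(\C)CC/C=C(\C)CO[Si](c2ccccc2)(c2ccccc2)C(C)(C)C)[C@H]1OS(C)(=O)=O | intermediate (not isolated)
23 | (1R,2R,6R)-3-methyl-5-oxo-6-(TBDPSO-farnesyl)-7-oxabicyclo[4.1.0]hept-3-en-2-yl acetate | CC(=O)O[C@@H]1C(C)=CC(=O)[C@]2(C/C=C(\C)CC/C=C(\C)CC/C=C(\C)CO[Si](c3ccccc3)(c3ccccc3)C(C)(C)C)O[C@H]12 | intermediate
24 | yanuthone L, (1R,2R,6R)-6-[(2E,6E,10E)-12-hydroxy-3,7,11-trimethyldodeca-2,6,10-trien-1-yl]-3-methyl-5-oxo-7-oxabicyclo[4.1.0]hept-3-en-2-yl acetate | CC(=O)O[C@@H]1C(C)=CC(=O)[C@]2(C/C=C(\C)CC/C=C(\C)CC/C=C(\C)CO)O[C@H]12 | target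

**Step count and risk**

Total step count: 20. Longest linear sequence: 15 steps (steps 1–7 and 13–20, from diol 1); the chain arm from farnesol contributes steps 8–12.

Steps most likely to fail:

1. Step 16. Attack on the wrong ketone face, or diversion of the Breslow intermediate into homoenolate, elimination or enolisation pathways, would erode the yield of 19. The fallback forms the same C4–C5 bond reductively and sets out from keto-enal 18. Treatment with SmI2 (divalent samarium) in THF/t-BuOH at −78 °C should effect ketyl–carbonyl (pinacol) cyclisation to the cis-diol (3aS,4S,5S,7aR)-2,2,7-trimethyl-4-(TBDPSO-farnesyl)-3a,4,5,7a-tetrahydro-1,3-benzodioxole-4,5-diol F1, with the new C5 hydroxyl anti to the C6 oxygen as is usual for pinacol cyclisations next to an alkoxy group. Oxidation of the secondary allylic hydroxyl of F1 with IBX in DMSO, which does not cleave glycols, returns to 19.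

2. Step 18. Acylation at the C6 hydroxyl, over-acylation or acyl migration would compromise the differentiation of the two secondary hydroxyls. The fallback replaces kinetic selectivity by a temporary tether and sets out from triol 20. Condensation with phenylboronic acid (toluene, azeotropic removal of water) should bridge the cis-1,3-related C1 and C5 oxygens as the C1,C5-O,O'-phenylboronate of the triol F2, leaving only the C6 hydroxyl free. Mesylation (MsCl, Et3N) gives the C6 mesylate of the phenylboronate F3. Transesterification with pinacol releases the C6 mesylate with free C1 and C5 hydroxyls F4. Acetylation of its only secondary hydroxyl (Ac2O, pyridine) delivers acetoxy mesylate 22, which is cyclised with DBU as in step 19.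

3. Step 13. Failure to generate the barium reagent, attack through the γ-carbon or loss of alkene geometry would block the fragment union. The fallback uses sulfone umpolung and sets out from chloride 14 and aldehyde 8. Displacement with PhSO2Na in DMF converts 14 into the allylic phenyl sulfone F5. Its lithio derivative (n-BuLi, THF, −78 °C) is added to 8 to give the β-hydroxy sulfone F6. Treatment of F6 with LiBHEt3 and catalytic PdCl2(dppp) should remove the allylic sulfonyl group by hydride delivery to the less hindered allyl terminus with retention of the E alkene and at the same time reduce the enoate, which returns the route at diol 17.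

**Further compounds**

F1 | step 16 | (3aS,4S,5S,7aR)-2,2,7-trimethyl-4-(TBDPSO-farnesyl)-3a,4,5,7a-tetrahydro-1,3-benzodioxole-4,5-diol (4,5-cis-diol) | CC1=C[C@H](O)[C@@](O)(C/C=C(\C)CC/C=C(\C)CC/C=C(\C)CO[Si](c3ccccc3)(c3ccccc3)C(C)(C)C)[C@H]2OC(C)(C)O[C@H]12
F2 | step 18 | C1,C5-O,O'-phenylboronate of triol 20 (six-membered boronate across the cis-1,3-diol, C6 hydroxyl free) | O[C@H]1[C@@H]2OB(c3ccccc3)O[C@@]1(C/C=C(\C)CC/C=C(\C)CC/C=C(\C)CO[Si](c3ccccc3)(c3ccccc3)C(C)(C)C)C(=O)C=C2C
F3 | step 18 | C6 methanesulfonate of phenylboronate F2 | CS(=O)(=O)O[C@H]1[C@@H]2OB(c3ccccc3)O[C@@]1(C/C=C(\C)CC/C=C(\C)CC/C=C(\C)CO[Si](c3ccccc3)(c3ccccc3)C(C)(C)C)C(=O)C=C2C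
F4 | step 18 | C6 methanesulfonate of triol 20 with free C1 and C5 hydroxyls | O[C@@H]1C(C)=CC(=O)[C@@](O)(C/C=C(\C)CC/C=C(\C)CC/C=C(\C)CO[Si](c2ccccc2)(c2ccccc2)C(C)(C)C)[C@H]1OS(C)(=O)=O
F5 | step 13 | tert-butyl{[(2E,6E,10E)-12-(benzenesulfonyl)-2,6,10-trimethyldodeca-2,6,10-trien-1-yl]oxy}diphenylsilane | O=S(=O)(c1ccccc1)C/C=C(\C)CC/C=C(\C)CC/C=C(\C)CO[Si](c1ccccc1)(c1ccccc1)C(C)(C)C
F6 | step 13 | methyl (2Z)-3-{(4R,5R)-5-[(3E,7E,11E)-2-(benzenesulfonyl)-13-{[tert-butyl(diphenyl)silyl]oxy}-1-hydroxy-4,8,12-trimethyltrideca-3,7,11-trien-1-yl]-2,2-dimethyl-1,3-dioxolan-4-yl}but-2-enoate (diastereomer mixture) | COC(=O)/C=C(/C)[C@H]1OC(C)(C)O[C@@H]1C(O)C(/C=C(\C)CC/C=C(\C)CC/C=C(\C)CO[Si](c1ccccc1)(c1ccccc1)C(C)(C)C)S(=O)(=O)c1ccccc1
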